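## Plan

1. Retrosynthetic cuts: C4 is first re-oxidised to a helper ketone. Then O1–C2 (ring C) is cut, then C3–C4 (the join between the ring A and ring B halves), and finally the 5-O–CH3 bond and the C6–prenyl bond of ring A.
2. Forward order: a ring A aldehyde is made by C-prenylation, sterically controlled bis-silylation and O-methylation. It is joined at C3–C4 to a ring B enol triflate, the carbinol is oxidised to a 1,2-diarylprop-2-en-1-one, and ring C is closed last.
3. Enabling feature: with C4 as a ketone, C2 is the unsubstituted beta-carbon of an enone six atoms from the C8a oxygen of ring A. C3–H lies between the C4 carbonyl and ring B and is therefore configurationally mobile. The 7-OH of ring A stands para to C4, so the helper oxygen can leave through a para-quinone methide.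
4. Stereochemistry: no chiral material is carried. The single stereocentre C3 (R) is set in the ring-closing step, where a racemising isoflavanone is funnelled into one enantiomer by RuCl[(R,R)-TsDPEN](p-cymene)/HCO2H (dynamic kinetic resolution). The C4 oxygen is removed in the same flask.

Key step: step 8

Remark: C3 of the target is read as R (priorities C2 > C1' of ring B > C4 > H). Chroman numbering (O1, C2, C3, C4, C4a, C5 to C8, C8a; ring B primed) is used for all open-chain precursors as well.

## Route

Step 1
Reactants: 1 2,4,6-trihydroxybenzaldehyde; 2 prenyl bromide (1-bromo-3-methylbut-2-ene)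
Product: 3 2,4,6-trihydroxy-3-(3-methylbut-2-en-1-yl)benzaldehyde
Conditions: KOH (1 equiv), H2O, 0 °C to rt
Reagents that add atoms: none
Why: C-alkylation of an ambident phloroglucinol-type phenoxide in water (the oxygens are hydrogen bonded and the allylic bromide is soft) should place the prenyl group on a ring carbon, and because the two free ring carbons of 1 are equivalent, mono-alkylation gives one constitution.

Step 2
Reactants: 3 2,4,6-trihydroxy-3-(3-methylbut-2-en-1-yl)benzaldehyde
Product: 4 4,6-bis(tert-butyldimethylsilyloxy)-2-hydroxy-3-(3-methylbut-2-en-1-yl)benzaldehyde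
Conditions: TBSCl (2.1 equiv), imidazole, CH2Cl2/DMF, 0 °C to rt
Reagents that add atoms: tert-butyldimethylsilyl chloride CC(C)(C)[Si](C)(C)Cl
Why: In this sterically controlled O-silylation the para 4-OH and the less hindered chelated 6-OH should react, whereas the 2-OH, wedged between the formyl and prenyl groups and hydrogen bonded to C=O, should stay free.

Step 3
Reactants: 4 4,6-bis(tert-butyldimethylsilyloxy)-2-hydroxy-3-(3-methylbut-2-en-1-yl)benzaldehyde
Product: 5 4,6-bis(tert-butyldimethylsilyloxy)-2-methoxy-3-(3-methylbut-2-en-1-yl)benzaldehyde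
Conditions: MeOH, PPh3, DIAD, THF, 0 °C to rt
Reagents that add atoms: methanol CO
Why: Mitsunobu etherification lets the remaining hindered phenol attack a methyl carbon, the smallest electrophile available, under neutral conditions that spare the base-labile aryl silyl ethers, the aldehyde and the prenyl alkene.

Step 4
Reactants: 6 1-(4-hydroxy-2-methoxyphenyl)ethan-1-one
Product: 7 1-[4-(tert-butyldimethylsilyloxy)-2-methoxyphenyl]ethan-1-one
Conditions: TBSCl, imidazole, DMF, rt
Reagents that add atoms: tert-butyldimethylsilyl chloride CC(C)(C)[Si](C)(C)Cl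
Why: This is a standard O-silylation of the only phenol, chosen so that all three phenol masks of the later precursor fall to one fluoride trigger.

Step 5
Reactants: 7 1-[4-(tert-butyldimethylsilyloxy)-2-methoxyphenyl]ethan-1-one
Product: 8 1-[4-(tert-butyldimethylsilyloxy)-2-methoxyphenyl]ethenyl trifluoromethanesulfonate
Conditions: KHMDS, THF, −78 °C; then PhNTf2, −78 °C to 0 °C
Reagents that add atoms: N-phenylbis(trifluoromethanesulfonimide) O=S(=O)(N(c1ccccc1)S(=O)(=O)C(F)(F)F)C(F)(F)F
Why: Enol triflate formation by O-sulfonylation of the potassium enolate of a methyl ketone has only one possible regiochemistry and turns the acetyl carbon into the future C3 as an alkenyl electrophile.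

Step 6
Reactants: 5 4,6-bis(tert-butyldimethylsilyloxy)-2-methoxy-3-(3-methylbut-2-en-1-yl)benzaldehyde; 8 1-[4-(tert-butyldimethylsilyloxy)-2-methoxyphenyl]ethenyl trifluoromethanesulfonate
Product: 9 rac-1-[4,6-bis(tert-butyldimethylsilyloxy)-2-methoxy-3-(3-methylbut-2-en-1-yl)phenyl]-2-[4-(tert-butyldimethylsilyloxy)-2-methoxyphenyl]prop-2-en-1-ol
Conditions: CrCl2 (4 equiv), NiCl2 (2 mol %), DMF, rt
Reagents that add atoms: none
Why: In the Nozaki–Hiyama–Kishi coupling zerovalent nickel inserts into the C–OTf bond and transmetalation gives a weakly basic alkenylchromium species that adds only to the aldehyde (C3–C4 bond), its trivalent chromium alkoxide should not trigger aryl-to-alkoxide silyl migration, and the carbinol centre forms as a racemate that step 7 erases.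

Step 7
Reactants: 9 rac-1-[4,6-bis(tert-butyldimethylsilyloxy)-2-methoxy-3-(3-methylbut-2-en-1-yl)phenyl]-2-[4-(tert-butyldimethylsilyloxy)-2-methoxyphenyl]prop-2-en-1-ol
Product: 10 1-[4,6-bis(tert-butyldimethylsilyloxy)-2-methoxy-3-(3-methylbut-2-en-1-yl)phenyl]-2-[4-(tert-butyldimethylsilyloxy)-2-methoxyphenyl]prop-2-en-1-one
Conditions: MnO2 (activated, excess), CH2Cl2, rt
Reagents that add atoms: none
Why: MnO2 oxidation is selective for an alcohol that is both allylic and benzylic, is neutral (so the ionisable carbinol, the silyl ethers and the prenyl group are left alone) and installs the helper C4 carbonyl.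

Step 8
Reactants: 10 1-[4,6-bis(tert-butyldimethylsilyloxy)-2-methoxy-3-(3-methylbut-2-en-1-yl)phenyl]-2-[4-(tert-butyldimethylsilyloxy)-2-methoxyphenyl]prop-2-en-1-one
Product: 15 (3R)-3-(4-hydroxy-2-methoxyphenyl)-5-methoxy-6-(3-methylbut-2-en-1-yl)chroman-7-ol, via triphenol enone 11 (not isolated), via racemic isoflavanone 12 (not isolated), via cis-isoflavan-4-ol 13 (not isolated), via para-quinone methide 14 (not isolated)
Conditions: TBAF (3.3 equiv), THF, 0 °C, Ar; then, same flask, HCO2H/Et3N (5:2), RuCl[(R,R)-TsDPEN](p-cymene) (5 mol %), 40 °C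
Reagents that add atoms: none
Why: Fluoride removes the three silyl groups, and the C8a phenoxide of 11 adds to the unsubstituted enone terminus C2 in an intramolecular oxa-Michael addition (6-endo-trig closure of ring C, forming O1–C2) before any hydride source is present. The closest known reaction types are the base-induced cyclisation of 2'-hydroxy-alpha-methylenedeoxybenzoins to isoflavanones and the Noyori-type asymmetric transfer hydrogenation of racemic isoflavanones under dynamic kinetic resolution followed by domino deoxygenation; here they are run in one flask. Isoflavanone 12 forms as a racemate, but its C3–H is alpha to the C4 ketone and benzylic to ring B, so Et3N and formate should interconvert the enantiomers through the enol (and through retro-oxa-Michael opening) faster than the ketone is reduced. The ruthenium hydride carrying (R,R)-TsDPEN fixes the face of the C4 carbonyl that is attacked and accepts only the enantiomer of 12 whose ring B points away from the incoming hydride, which should give cis-(3R,4R)-13 and thereby sets C3 as R. The 7-OH para to C4, supported by O1 and the 5-OMe group, then expels the C4 hydroxyl as water to give para-quinone methide 14, which takes up a second hydride at C4, so the helper oxygen is gone and C3, no longer acidic, keeps its configuration. The selectivities needed are secured by the substrate and the order of addition: only the C8a oxygen can reach C2 in a six-membered ring (7-OH and 4'-OH cannot), closure precedes Ru–H so the enone C=C is not reduced, the unpolarised prenyl alkene is inert to the polar hydride/proton transfer, and the methylated 2'-oxygen cannot trap 14 as a pterocarpan.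

## Compound list

1 | 2,4,6-trihydroxybenzaldehyde | O=Cc1c(O)cc(O)cc1O | starting material
2 | prenyl bromide (1-bromo-3-methylbut-2-ene) | CC(C)=CCBr | starting material
3 | 2,4,6-trihydroxy-3-(3-methylbut-2-en-1-yl)benzaldehyde | O=Cc1c(O)cc(O)c(CC=C(C)C)c1O | intermediate
4 | 4,6-bis(tert-butyldimethylsilyloxy)-2-hydroxy-3-(3-methylbut-2-en-1-yl)benzaldehyde | O=Cc1c(O[Si](C)(C)C(C)(C)C)cc(O[Si](C)(C)C(C)(C)C)c(CC=C(C)C)c1O | intermediate
5 | 4,6-bis(tert-butyldimethylsilyloxy)-2-methoxy-3-(3-methylbut-2-en-1-yl)benzaldehyde | O=Cc1c(O[Si](C)(C)C(C)(C)C)cc(O[Si](C)(C)C(C)(C)C)c(CC=C(C)C)c1OC | intermediate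
6 | 1-(4-hydroxy-2-methoxyphenyl)ethan-1-one | CC(=O)c1ccc(O)cc1OC | starting material
7 | 1-[4-(tert-butyldimethylsilyloxy)-2-methoxyphenyl]ethan-1-one | CC(=O)c1ccc(O[Si](C)(C)C(C)(C)C)cc1OC | intermediate
8 | 1-[4-(tert-butyldimethylsilyloxy)-2-methoxyphenyl]ethenyl trifluoromethanesulfonate | C=C(OS(=O)(=O)C(F)(F)F)c1ccc(O[Si](C)(C)C(C)(C)C)cc1OC | intermediate
9 | rac-1-[4,6-bis(tert-butyldimethylsilyloxy)-2-methoxy-3-(3-methylbut-2-en-1-yl)phenyl]-2-[4-(tert-butyldimethylsilyloxy)-2-methoxyphenyl]prop-2-en-1-ol | C=C(c1ccc(O[Si](C)(C)C(C)(C)C)cc1OC)C(O)c1c(O[Si](C)(C)C(C)(C)C)cc(O[Si](C)(C)C(C)(C)C)c(CC=C(C)C)c1OC | intermediate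
10 | 1-[4,6-bis(tert-butyldimethylsilyloxy)-2-methoxy-3-(3-methylbut-2-en-1-yl)phenyl]-2-[4-(tert-butyldimethylsilyloxy)-2-methoxyphenyl]prop-2-en-1-one | C=C(c1ccc(O[Si](C)(C)C(C)(C)C)cc1OC)C(=O)c1c(O[Si](C)(C)C(C)(C)C)cc(O[Si](C)(C)C(C)(C)C)c(CC=C(C)C)c1OC | intermediate
11 | 1-[4,6-dihydroxy-2-methoxy-3-(3-methylbut-2-en-1-yl)phenyl]-2-(4-hydroxy-2-methoxyphenyl)prop-2-en-1-one (triphenol enone) | C=C(c1ccc(O)cc1OC)C(=O)c1c(O)cc(O)c(CC=C(C)C)c1OC | intermediate
12 | rac-7-hydroxy-3-(4-hydroxy-2-methoxyphenyl)-5-methoxy-6-(3-methylbut-2-en-1-yl)chroman-4-one (racemic isoflavanone) | COc1cc(O)ccc1C1COc2cc(O)c(CC=C(C)C)c(OC)c2C1=O | intermediate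
13 | (3R,4R)-3-(4-hydroxy-2-methoxyphenyl)-5-methoxy-6-(3-methylbut-2-en-1-yl)chromane-4,7-diol (cis-isoflavan-4-ol) | COc1cc(O)ccc1[C@@H]1COc2cc(O)c(CC=C(C)C)c(OC)c2[C@@H]1O | intermediate
14 | (3R)-3-(4-hydroxy-2-methoxyphenyl)-5-methoxy-6-(3-methylbut-2-en-1-yl)-2,3-dihydro-7H-chromen-7-one (para-quinone methide) | COc1cc(O)ccc1[C@@H]1COC2=CC(=O)C(CC=C(C)C)=C(OC)C2=C1 | intermediate
15 | (3R)-3-(4-hydroxy-2-methoxyphenyl)-5-methoxy-6-(3-methylbut-2-en-1-yl)chroman-7-ol | COc1cc(O)ccc1[C@@H]1COc2cc(O)c(CC=C(C)C)c(OC)c2C1 | target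

## Step count and risks

Total step count: 8. Longest linear sequence: 6 (steps 1, 2, 3, 6, 7, 8).

Steps most likely to fail:

**Step 8.** Three processes may go wrong.
- The ruthenium hydride cycle may be slowed by fluoride and ammonium salts carried over from the desilylation.
- Hydride transfer may be sluggish to a carbonyl that is deactivated by three oxygen donors and flanked by the 5-OMe group.
- Proton loss from C3 at the quinone methide stage would erode configurational purity or stall the deoxygenation.

The fallback sets out from 10 and comes back at 15. It separates ring closure, stereocontrol and deoxygenation. Treatment of 10 with TBAF alone and aqueous work-up should give isolated 12. TBSCl/imidazole then re-silylates both phenols to the bis-silyl isoflavanone F1, whose ketone is more electrophilic because no phenoxide feeds into it. RuCl[(R,R)-TsDPEN](p-cymene) with HCO2H/Et3N should stop at the bis-silyl cis-(3R,4R)-isoflavan-4-ol F2, since no free 7-OH can expel the hydroxyl. Ionic hydrogenation (Et3SiH in large excess, BF3·OEt2, CH2Cl2, −78 °C) captures the C4 cation at low temperature to give the bis-silyl (3R)-isoflavan F3. TBAF then releases 15.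

**Step 2.** The two chelated hydroxyls may be poorly discriminated, or the silyl groups may scramble, so that the methylation of step 3 would hit the wrong oxygen.

The fallback sets out from 1 and comes back at 4, bypassing step 1 as well. It fixes the regiochemistry by a sigmatropic shift instead of by sterics. TBSCl (2 equiv)/imidazole converts 1, whose two ortho hydroxyls are equivalent, into 4,6-bis(tert-butyldimethylsilyloxy)-2-hydroxybenzaldehyde F4. Copper-catalysed O-alkylation with 3-chloro-3-methylbut-1-yne (CuCl2 cat., DBU, MeCN, 0 °C) gives the 1,1-dimethylpropargyl ether F5. Semi-hydrogenation (H2, Pd/CaCO3 poisoned with Pb(OAc)2, quinoline) gives the 1,1-dimethylallyl ether F6. Heating (toluene, 110 °C) triggers an aromatic Claisen rearrangement that can reach only the one free ortho carbon. This delivers 4 with the hydroxyl to be methylated automatically next to the prenyl group.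

**Step 6.** Addition of the alkenylchromium species to a di-ortho-substituted, electron-rich aldehyde may be slow. It would then compete with reductive dimerisation or protonolysis of the alkenyl metal.

The fallback sets out from 5 and comes back at 10, bypassing step 7. It forms the C3–C1' bond by enolate arylation instead of the C3–C4 bond by carbonyl addition. MeMgBr (THF, −78 °C) adds to 5 to give the 1-arylethanol F7, and MnO2 oxidises it to the acetophenone F8. Commercial 4-bromo-3-methoxyphenol is silylated (TBSCl, imidazole) to the aryl bromide F9. Palladium-catalysed ketone alpha-arylation of F8 with F9 (Pd2(dba)3, XPhos, K3PO4, toluene, 80 °C) gives the deoxybenzoin F10; the weak base is chosen to limit silyl transfer to the enolate. Alpha-methylenation (paraformaldehyde, iPr2NH·CF3CO2H, THF, reflux) then returns to 10.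

## Further compounds

F1 | step 8 | rac-7-(tert-butyldimethylsilyloxy)-3-[4-(tert-butyldimethylsilyloxy)-2-methoxyphenyl]-5-methoxy-6-(3-methylbut-2-en-1-yl)chroman-4-one | COc1cc(O[Si](C)(C)C(C)(C)C)ccc1C1COc2cc(O[Si](C)(C)C(C)(C)C)c(CC=C(C)C)c(OC)c2C1=O
F2 | step 8 | (3R,4R)-7-(tert-butyldimethylsilyloxy)-3-[4-(tert-butyldimethylsilyloxy)-2-methoxyphenyl]-5-methoxy-6-(3-methylbut-2-en-1-yl)chroman-4-ol | COc1cc(O[Si](C)(C)C(C)(C)C)ccc1[C@@H]1COc2cc(O[Si](C)(C)C(C)(C)C)c(CC=C(C)C)c(OC)c2[C@@H]1O
F3 | step 8 | (3R)-7-(tert-butyldimethylsilyloxy)-3-[4-(tert-butyldimethylsilyloxy)-2-methoxyphenyl]-5-methoxy-6-(3-methylbut-2-en-1-yl)chroman | COc1cc(O[Si](C)(C)C(C)(C)C)ccc1[C@@H]1COc2cc(O[Si](C)(C)C(C)(C)C)c(CC=C(C)C)c(OC)c2C1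
F4 | step 2 | 4,6-bis(tert-butyldimethylsilyloxy)-2-hydroxybenzaldehyde | O=Cc1c(O)cc(O[Si](C)(C)C(C)(C)C)cc1O[Si](C)(C)C(C)(C)C
F5 | step 2 | 4,6-bis(tert-butyldimethylsilyloxy)-2-(2-methylbut-3-yn-2-yloxy)benzaldehyde | O=Cc1c(OC(C)(C)C#C)cc(O[Si](C)(C)C(C)(C)C)cc1O[Si](C)(C)C(C)(C)C
F6 | step 2 | 4,6-bis(tert-butyldimethylsilyloxy)-2-(2-methylbut-3-en-2-yloxy)benzaldehyde | O=Cc1c(OC(C)(C)C=C)cc(O[Si](C)(C)C(C)(C)C)cc1O[Si](C)(C)C(C)(C)C
F7 | step 6 | rac-1-[4,6-bis(tert-butyldimethylsilyloxy)-2-methoxy-3-(3-methylbut-2-en-1-yl)phenyl]ethan-1-ol | CC(O)c1c(O[Si](C)(C)C(C)(C)C)cc(O[Si](C)(C)C(C)(C)C)c(CC=C(C)C)c1OC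
F8 | step 6 | 1-[4,6-bis(tert-butyldimethylsilyloxy)-2-methoxy-3-(3-methylbut-2-en-1-yl)phenyl]ethan-1-one | CC(=O)c1c(O[Si](C)(C)C(C)(C)C)cc(O[Si](C)(C)C(C)(C)C)c(CC=C(C)C)c1OC
F9 | step 6 | (4-bromo-3-methoxyphenoxy)(tert-butyl)dimethylsilane | COc1cc(O[Si](C)(C)C(C)(C)C)ccc1Br
F10 | step 6 | 1-[4,6-bis(tert-butyldimethylsilyloxy)-2-methoxy-3-(3-methylbut-2-en-1-yl)phenyl]-2-[4-(tert-butyldimethylsilyloxy)-2-methoxyphenyl]ethan-1-one | COc1cc(O[Si](C)(C)C(C)(C)C)ccc1CC(=O)c1c(O[Si](C)(C)C(C)(C)C)cc(O[Si](C)(C)C(C)(C)C)c(CC=C(C)C)c1OC
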